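Ring C is read as an acyloin: the C3 carbinol stands next to the C4 ketone. Moving C2 back from C3 to C4 contracts the pyranone to a 2-aryl-2,3-dihydrobenzofuran whose tertiary carbinol carbon (C4) carries C3 as a formyl group.
Cuts in retrosynthetic order: the three aryl acetates; C2–C3 (reverse 1,2-shift); O1–C2 (phenol onto epoxide); C4–C4a (Stille coupling); C6–CMe2 (aromatic Claisen rearrangement of a prenyl ether).
Forward: ring A is built from phloroglucinol and made ready as a single iodide by way of a mirror-symmetric phenol. Ring B comes in as a (Z)-alkenylstannane, the halves are joined at C4–C4a, the furan ring closes at O1–C2, and it is then enlarged by one carbon to ring C.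
Stereochemistry: Sharpless epoxidation with L-(+)-tartrate fixes the benzylic carbon, SN2 opening inverts it to (R)-C2, C2 migrates with retention, and C3 is created in the shift trans to the aryl group.
Acetates protect all three phenols: they make ring A a poor rival migrating group, keep both benzylic carbons from ionising, withstand the silyl Lewis acid and leave together in the last step.

Key step: step 13

Assumption: the SMILES is read as the (2R,3R), 2,3-trans flavanonol; flavanonol atom numbers (O1, C2, C3, C4, C4a, C5 to C8, C8a) are used for the same atoms in all intermediates.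

Step 1
Reactants: 1 phloroglucinol
Product: 2 5-hydroxy-1,3-phenylene diacetate
Conditions: Ac2O (2.0 equiv), pyridine, THF, 0 °C → rt
Reagents that add atoms: acetic anhydride, CC(=O)OC(C)=O
Why: Statistical O-acetylation of the threefold-symmetric triol: two equivalents of anhydride should make the diacetate the main component, and the separated mono- and triacetate can be fed back.

Step 2
Reactants: 2 5-hydroxy-1,3-phenylene diacetate; 3 3-methylbut-2-en-1-ol
Product: 4 5-[(3-methylbut-2-en-1-yl)oxy]-1,3-phenylene diacetate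
Conditions: PPh3, DIAD, THF, 0 °C → rt
Reagents that add atoms: none
Why: Mitsunobu etherification joins the acidic phenol to the primary allylic carbon without base, so the acetyl scrambling and the C-alkylation that plague basic prenylation of phloroglucinols should be avoided.

Step 3
Reactants: 4 5-[(3-methylbut-2-en-1-yl)oxy]-1,3-phenylene diacetate
Product: 6 2-(2-methylbut-3-en-2-yl)benzene-1,3,5-triyl triacetate, via rearranged phenol 5 (not isolated)
Conditions: Ac2O (5 equiv), PhNEt2, 190 °C, sealed tube
Reagents that add atoms: acetic anhydride, CC(=O)OC(C)=O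
Why: Aromatic Claisen rearrangement ([3,3]-sigmatropic, allyl inversion) places the 1,1-dimethylallyl group on either of the two equivalent ortho carbons, and acetylation of phenol 5 as it forms stops its addition to the new alkene and restores a mirror-symmetric ring.

Step 4
Reactants: 6 2-(2-methylbut-3-en-2-yl)benzene-1,3,5-triyl triacetate
Product: 7 5-hydroxy-2-(2-methylbut-3-en-2-yl)-1,3-phenylene diacetate
Conditions: pyrrolidine (1.0 equiv), THF, −20 → 0 °C
Reagents that add atoms: none
Why: Chemoselective aminolysis of an aryl ester: the two acetates beside the quaternary carbon are shielded, so one equivalent of the amine should remove only the acetate para to the side chain and thus single out the oxygen that becomes O1.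

Step 5
Reactants: 7 5-hydroxy-2-(2-methylbut-3-en-2-yl)-1,3-phenylene diacetate
Product: 8 5-hydroxy-4-iodo-2-(2-methylbut-3-en-2-yl)-1,3-phenylene diacetate
Conditions: NIS (1.0 equiv), TFA (10 mol %), MeCN, −20 → 0 °C, dark
Reagents that add atoms: N-iodosuccinimide, O=C1CCC(=O)N1I
Why: Electrophilic aromatic iodination is directed by the free hydroxyl to its two equivalent ortho carbons (para is blocked), so a single regioisomer with the halogen on the future C4a can form, and the hindered monosubstituted alkene is far less nucleophilic than the phenol ring.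

Step 6
Reactants: 8 5-hydroxy-4-iodo-2-(2-methylbut-3-en-2-yl)-1,3-phenylene diacetate
Product: 9 5-[(tert-butyldimethylsilyl)oxy]-4-iodo-2-(2-methylbut-3-en-2-yl)-1,3-phenylene diacetate
Conditions: TBSOTf, 2,6-lutidine, CH2Cl2, 0 °C
Reagents that add atoms: tert-butyldimethylsilyl trifluoromethanesulfonate, CC(C)(C)[Si](C)(C)OS(=O)(=O)C(F)(F)F
Why: Silyl ether formation masks the phenol, which would bind titanium in step 10, as a group that bifluoride can later remove beside aryl acetates.

Step 7
Reactants: 10 4-iodophenyl acetate; 11 prop-2-yn-1-ol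
Product: 12 4-(3-hydroxyprop-1-yn-1-yl)phenyl acetate
Conditions: PdCl2(PPh3)2 (2 mol %), CuI (4 mol %), Et3N, THF, rt
Reagents that add atoms: none
Why: Sonogashira coupling of an aryl iodide with a terminal alkyne runs at room temperature in amine base, conditions that the aryl acetate and the free alcohol tolerate.

Step 8
Reactants: 12 4-(3-hydroxyprop-1-yn-1-yl)phenyl acetate
Product: 13 4-[(Z)-3-hydroxy-2-(tributylstannyl)prop-1-en-1-yl]phenyl acetate
Conditions: Bu3SnH (1.1 equiv, slow addition), [Cp*RuCl]4 (1.5 mol %), CH2Cl2, rt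
Reagents that add atoms: tributyltin hydride, CCCC[SnH](CCCC)CCCC
Why: Ruthenium-catalysed trans-hydrostannation of a propargylic alcohol: hydrogen bonding of the hydroxyl to the Ru–Cl unit should place tin on the proximal carbon and hydrogen is delivered anti, so the aryl group ends cis to tin and trans to CH2OH.

Step 9
Reactants: 9 5-[(tert-butyldimethylsilyl)oxy]-4-iodo-2-(2-methylbut-3-en-2-yl)-1,3-phenylene diacetate; 13 4-[(Z)-3-hydroxy-2-(tributylstannyl)prop-1-en-1-yl]phenyl acetate
Product: 14 4-[(E)-1-(4-acetoxyphenyl)-3-hydroxyprop-1-en-2-yl]-5-[(tert-butyldimethylsilyl)oxy]-2-(2-methylbut-3-en-2-yl)-1,3-phenylene diacetate (the two aryl groups cis)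
Conditions: Pd2(dba)3 (5 mol %), AsPh3 (20 mol %), CuI (20 mol %), DMF, 50 °C
Reagents that add atoms: none
Why: Stille coupling with copper co-catalysis forms the C4–C4a bond with retention of the alkene geometry under neutral, fluoride-free conditions that spare the acetates and the silyl ether.

Step 10
Reactants: 14 4-[(E)-1-(4-acetoxyphenyl)-3-hydroxyprop-1-en-2-yl]-5-[(tert-butyldimethylsilyl)oxy]-2-(2-methylbut-3-en-2-yl)-1,3-phenylene diacetate
Product: 15 4-[(2S,3S)-3-(4-acetoxyphenyl)-2-(hydroxymethyl)oxiran-2-yl]-5-[(tert-butyldimethylsilyl)oxy]-2-(2-methylbut-3-en-2-yl)-1,3-phenylene diacetate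
Conditions: Ti(OiPr)4 (20 mol %), L-(+)-diethyl tartrate (24 mol %), t-BuOOH (2 equiv, decane), 4 Å MS, CH2Cl2, −20 °C
Reagents that add atoms: tert-butyl hydroperoxide, CC(C)(C)OO
Why: Sharpless asymmetric epoxidation: the titanium tartrate complex is anchored on the allylic hydroxyl, so the isolated vinyl group is left alone, and with L-(+)-tartrate an (E)-2,3-diarylallyl alcohol, a classic substrate class, should take up oxygen on the face that gives the (2S,3S)-epoxide, which sets both epoxide carbons at once.

Step 11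
Reactants: 15 4-[(2S,3S)-3-(4-acetoxyphenyl)-2-(hydroxymethyl)oxiran-2-yl]-5-[(tert-butyldimethylsilyl)oxy]-2-(2-methylbut-3-en-2-yl)-1,3-phenylene diacetate
Product: 16 4-[(2R,3S)-3-(4-acetoxyphenyl)-2-formyloxiran-2-yl]-5-[(tert-butyldimethylsilyl)oxy]-2-(2-methylbut-3-en-2-yl)-1,3-phenylene diacetate
Conditions: Dess–Martin periodinane (1.3 equiv), CH2Cl2, 0 °C → rt
Reagents that add atoms: none
Why: Dess–Martin oxidation of a 2,3-epoxy alcohol to the epoxy aldehyde is routine, non-basic and cannot epimerise the fully substituted α-carbon (only the descriptor changes), and the new formyl group disfavours heterolysis of the tertiary C–O bond in the next step.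

Step 12
Reactants: 16 4-[(2R,3S)-3-(4-acetoxyphenyl)-2-formyloxiran-2-yl]-5-[(tert-butyldimethylsilyl)oxy]-2-(2-methylbut-3-en-2-yl)-1,3-phenylene diacetate
Product: 18 (2R,3R)-2-(4-acetoxyphenyl)-3-formyl-3-hydroxy-5-(2-methylbut-3-en-2-yl)-2,3-dihydrobenzofuran-4,6-diyl diacetate, via free phenol 17 (not isolated)
Conditions: KHF2 (2 equiv), MeOH, rt; solvent exchange; Et3N (30 mol %), MeCN (0.01 M), 45 °C
Reagents that add atoms: none
Why: Bifluoride cleaves the aryl silyl ether selectively beside aryl acetates, and the phenolate then opens the epoxide intramolecularly at the benzylic carbon (5-endo, the 4-exo mode being impossible), an SN2 event whose inversion turns the S epoxide carbon into (R)-C2 and leaves the aryl group cis to the new tertiary hydroxyl.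

Step 13
Reactants: 18 (2R,3R)-2-(4-acetoxyphenyl)-3-formyl-3-hydroxy-5-(2-methylbut-3-en-2-yl)-2,3-dihydrobenzofuran-4,6-diyl diacetate
Product: 21 (2R,3R)-2-(4-acetoxyphenyl)-3-hydroxy-6-(2-methylbut-3-en-2-yl)-4-oxochromane-5,7-diyl diacetate, via silyl ether 19 (not isolated), via silylated ketol 20 (not isolated)
Conditions: TMSOTf (1.3 equiv), 2,6-lutidine (1.1 equiv), CH2Cl2, −78 → −20 °C; then aq. citric acid, THF, 0 °C
Reagents that add atoms: none
Why: Proposed new method: TMSOTf first caps the tertiary hydroxyl (19); the small excess then silylates the formyl oxygen, and as the lone pair of the siloxy oxygen makes C4 a carbonyl the C2–C4 σ bond slides suprafacially to the formyl carbon and becomes C2–C3, after which Me3Si+ leaves the C4 oxygen and carries the chain (20, whose 3-O-silyl group falls off in the citric acid wash). The closest known reactions are the Lewis-acid rearrangement of α,α-disubstituted α-siloxy aldehydes to α-siloxy ketones, the acyloin ring enlargement of 1-hydroxycycloalkanecarbaldehydes and the D-homo rearrangement of 17-hydroxy-20-keto steroids; a benzofuranol carbaldehyde with an oxygen-bearing migrating carbon lies outside these. Ring C is not closed by a cyclisation: the five-membered O1–C2–C4–C4a–C8a ring takes up C3 between C2 and C4 and so grows to the six-membered pyranone. C2 migrates with retention, so the R configuration from step 12 persists; C3 is set by the formyl rotamer, because a five-membered metal chelate with both oxygens syn would turn the wrong formyl face to C2 and give the 2,3-cis ketol from this epimer, whereas two silylated oxygens cannot chelate, repel each other and should react from the anti rotamer, in which the silylated formyl oxygen lies under the ring face that bears only H-2, giving (3R), the trans and also the more stable diequatorial isomer. The step needs C2 to migrate faster than the aryl carbon C4a, whose shift would give a 4-hydroxychroman-3-one with an epimerisable C2: the two acetates make ring A a poor ipso nucleophile, while C2 is a secondary benzylic carbon with an oxygen lone pair at its side and leads to the conjugated aryl ketone. The 4'-acetate keeps C2 from ionising away from C4 (which would racemise it), and the electron-poor ring A together with the adjacent formyl group disfavours loss of the tertiary oxygen and aromatisation to a benzofuran.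

Step 14
Reactants: 21 (2R,3R)-2-(4-acetoxyphenyl)-3-hydroxy-6-(2-methylbut-3-en-2-yl)-4-oxochromane-5,7-diyl diacetate
Product: 22 (2R,3R)-3,5,7-trihydroxy-2-(4-hydroxyphenyl)-6-(2-methylbut-3-en-2-yl)chroman-4-one
Conditions: HCl (0.5 M in MeOH), 35 °C
Reagents that add atoms: none
Why: Acid-catalysed transesterification removes all three aryl acetates (two of them now vinylogous anhydrides of the C4 ketone) without base, so neither ring opening at C2 nor epimerisation at C3 should occur, and dilute methanolic HCl is too weak to protonate the monosubstituted alkene.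

Compound list
1 | phloroglucinol | Oc1cc(O)cc(O)c1 | starting material
2 | 5-hydroxy-1,3-phenylene diacetate | CC(=O)Oc1cc(O)cc(OC(C)=O)c1 | intermediate
3 | 3-methylbut-2-en-1-ol | CC(C)=CCO | starting material
4 | 5-[(3-methylbut-2-en-1-yl)oxy]-1,3-phenylene diacetate | CC(C)=CCOc1cc(OC(C)=O)cc(OC(C)=O)c1 | intermediate
5 | 5-hydroxy-4-(2-methylbut-3-en-2-yl)-1,3-phenylene diacetate | C=CC(C)(C)c1c(O)cc(OC(C)=O)cc1OC(C)=O | intermediate
6 | 2-(2-methylbut-3-en-2-yl)benzene-1,3,5-triyl triacetate | C=CC(C)(C)c1c(OC(C)=O)cc(OC(C)=O)cc1OC(C)=O | intermediate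
7 | 5-hydroxy-2-(2-methylbut-3-en-2-yl)-1,3-phenylene diacetate | C=CC(C)(C)c1c(OC(C)=O)cc(O)cc1OC(C)=O | intermediate
8 | 5-hydroxy-4-iodo-2-(2-methylbut-3-en-2-yl)-1,3-phenylene diacetate | C=CC(C)(C)c1c(OC(C)=O)cc(O)c(I)c1OC(C)=O | intermediate
9 | 5-[(tert-butyldimethylsilyl)oxy]-4-iodo-2-(2-methylbut-3-en-2-yl)-1,3-phenylene diacetate | C=CC(C)(C)c1c(OC(C)=O)cc(O[Si](C)(C)C(C)(C)C)c(I)c1OC(C)=O | intermediate
10 | 4-iodophenyl acetate | CC(=O)Oc1ccc(I)cc1 | starting material
11 | prop-2-yn-1-ol | C#CCO | starting material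
12 | 4-(3-hydroxyprop-1-yn-1-yl)phenyl acetate | CC(=O)Oc1ccc(C#CCO)cc1 | intermediate
13 | 4-[(Z)-3-hydroxy-2-(tributylstannyl)prop-1-en-1-yl]phenyl acetate | OC/C(=C/c1ccc(OC(C)=O)cc1)[Sn](CCCC)(CCCC)CCCC | intermediate
14 | 4-[(E)-1-(4-acetoxyphenyl)-3-hydroxyprop-1-en-2-yl]-5-[(tert-butyldimethylsilyl)oxy]-2-(2-methylbut-3-en-2-yl)-1,3-phenylene diacetate | OC/C(=C/c1ccc(OC(C)=O)cc1)c1c(O[Si](C)(C)C(C)(C)C)cc(OC(C)=O)c(C(C)(C)C=C)c1OC(C)=O | intermediate
15 | 4-[(2S,3S)-3-(4-acetoxyphenyl)-2-(hydroxymethyl)oxiran-2-yl]-5-[(tert-butyldimethylsilyl)oxy]-2-(2-methylbut-3-en-2-yl)-1,3-phenylene diacetate | OC[C@]1(c2c(O[Si](C)(C)C(C)(C)C)cc(OC(C)=O)c(C(C)(C)C=C)c2OC(C)=O)O[C@H]1c1ccc(OC(C)=O)cc1 | intermediate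
16 | 4-[(2R,3S)-3-(4-acetoxyphenyl)-2-formyloxiran-2-yl]-5-[(tert-butyldimethylsilyl)oxy]-2-(2-methylbut-3-en-2-yl)-1,3-phenylene diacetate | O=C[C@]1(c2c(O[Si](C)(C)C(C)(C)C)cc(OC(C)=O)c(C(C)(C)C=C)c2OC(C)=O)O[C@H]1c1ccc(OC(C)=O)cc1 | intermediate
17 | 4-[(2R,3S)-3-(4-acetoxyphenyl)-2-formyloxiran-2-yl]-5-hydroxy-2-(2-methylbut-3-en-2-yl)-1,3-phenylene diacetate | O=C[C@]1(c2c(O)cc(OC(C)=O)c(C(C)(C)C=C)c2OC(C)=O)O[C@H]1c1ccc(OC(C)=O)cc1 | intermediate
18 | (2R,3R)-2-(4-acetoxyphenyl)-3-formyl-3-hydroxy-5-(2-methylbut-3-en-2-yl)-2,3-dihydrobenzofuran-4,6-diyl diacetate (2-aryl cis to 3-hydroxyl) | O=C[C@@]1(O)c2c(OC(C)=O)c(C(C)(C)C=C)c(OC(C)=O)cc2O[C@@H]1c1ccc(OC(C)=O)cc1 | intermediate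
19 | (2R,3R)-2-(4-acetoxyphenyl)-3-formyl-5-(2-methylbut-3-en-2-yl)-3-[(trimethylsilyl)oxy]-2,3-dihydrobenzofuran-4,6-diyl diacetate | O=C[C@@]1(O[Si](C)(C)C)c2c(OC(C)=O)c(C(C)(C)C=C)c(OC(C)=O)cc2O[C@@H]1c1ccc(OC(C)=O)cc1 | intermediate
20 | (2R,3R)-2-(4-acetoxyphenyl)-6-(2-methylbut-3-en-2-yl)-4-oxo-3-[(trimethylsilyl)oxy]chromane-5,7-diyl diacetate | C=CC(C)(C)c1c(OC(C)=O)cc2c(c1OC(C)=O)C(=O)[C@H](O[Si](C)(C)C)[C@@H](c1ccc(OC(C)=O)cc1)O2 | intermediate
21 | (2R,3R)-2-(4-acetoxyphenyl)-3-hydroxy-6-(2-methylbut-3-en-2-yl)-4-oxochromane-5,7-diyl diacetate | C=CC(C)(C)c1c(OC(C)=O)cc2c(c1OC(C)=O)C(=O)[C@H](O)[C@@H](c1ccc(OC(C)=O)cc1)O2 | intermediate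
22 | (2R,3R)-3,5,7-trihydroxy-2-(4-hydroxyphenyl)-6-(2-methylbut-3-en-2-yl)chroman-4-one | C=CC(C)(C)c1c(O)cc2c(c1O)C(=O)[C@H](O)[C@@H](c1ccc(O)cc1)O2 | target

Total step count: 14. Longest linear sequence: 12 steps (steps 1–6 and 9–14).

Steps most likely to fail

1. Step 13.
- Possible failure: migration of the aryl carbon C4a in place of C2; heterolysis of the C2–C4 bond followed by reclosure with loss of configuration at C2; weak rotamer control at C3; or acetyl transfer from O5 to the tertiary oxygen before silylation.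
- Fallback by known chemistry, from 9 back to 21: the three-carbon chain is laid down in linear form, so no skeletal shift is needed. Carbonylative Heck coupling of 9 with 4-acetoxystyrene (CO, PdCl2(PPh3)2, Et3N, dioxane) would give the 2'-silyloxy chalcone F1. Nucleophilic asymmetric epoxidation of the enone (t-BuOOH, La(OiPr)3, (S)-BINOL, Ph3As=O, THF), which ignores the isolated vinyl group, would give the (2R,3S)-epoxy ketone F2. KHF2 in MeOH would release the 2'-hydroxy epoxy ketone F3. Its acid-catalysed 6-endo opening at the benzylic carbon with inversion, the classical chalcone epoxide route to trans-flavanonols, would give 21.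

2. Step 12.
- Possible failure: sluggish 5-endo attack, which leaves time for lactol formation between the phenol and the formyl group, for acetyl transfer between oxygens, or for a formyl shift to the benzylic carbon.
- Fallback, from 15 back to 18: the ring is closed one oxidation level lower. KHF2 in MeOH on 15 would give the phenolic epoxy alcohol F4. Ti(OiPr)4 in CH2Cl2 at 0 °C binds the epoxy alcohol through its CH2OH group, the known activation for C3-selective opening of 2,3-epoxy alcohols. The phenol should then open the benzylic carbon with the same inversion to give the dihydrobenzofuran diol F5. Parikh–Doering oxidation of the primary alcohol would give 18.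

3. Step 9.
- Possible failure: slow transmetalation to an aryl-palladium centre flanked by two ortho oxygens, so that protodestannylation and homocoupling take over.
- Fallback, from 13 and 9 back to 14: the roles of the partners are exchanged and tin is replaced by boron. Iododestannylation of 13 (I2, CH2Cl2, retention) would give the (Z)-2-iodoallyl alcohol F6. Miyaura borylation of 9 (B2pin2, PdCl2(dppf), KOAc, dioxane) would give the aryl pinacol boronate F7. Suzuki–Miyaura coupling of the two (Pd(OAc)2, SPhos, anhydrous K3PO4, toluene) would give 14.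

Further compounds
F1 | step 13 | 2'-silyloxy chalcone, 4-[(E)-3-(4-acetoxyphenyl)prop-2-enoyl]-5-[(tert-butyldimethylsilyl)oxy]-2-(2-methylbut-3-en-2-yl)-1,3-phenylene diacetate | CC(=O)Oc1ccc(/C=C/C(=O)c2c(O[Si](C)(C)C(C)(C)C)cc(OC(C)=O)c(C(C)(C)C=C)c2OC(C)=O)cc1
F2 | step 13 | (2R,3S)-epoxy ketone, 4-{[(2R,3S)-3-(4-acetoxyphenyl)oxiran-2-yl]carbonyl}-5-[(tert-butyldimethylsilyl)oxy]-2-(2-methylbut-3-en-2-yl)-1,3-phenylene diacetate | O=C(c1c(O[Si](C)(C)C(C)(C)C)cc(OC(C)=O)c(C(C)(C)C=C)c1OC(C)=O)[C@@H]1O[C@H]1c1ccc(OC(C)=O)cc1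
F3 | step 13 | 2'-hydroxy epoxy ketone, 4-{[(2R,3S)-3-(4-acetoxyphenyl)oxiran-2-yl]carbonyl}-5-hydroxy-2-(2-methylbut-3-en-2-yl)-1,3-phenylene diacetate | O=C(c1c(O)cc(OC(C)=O)c(C(C)(C)C=C)c1OC(C)=O)[C@@H]1O[C@H]1c1ccc(OC(C)=O)cc1
F4 | step 12 | phenolic epoxy alcohol, 4-[(2S,3S)-3-(4-acetoxyphenyl)-2-(hydroxymethyl)oxiran-2-yl]-5-hydroxy-2-(2-methylbut-3-en-2-yl)-1,3-phenylene diacetate | OC[C@]1(c2c(O)cc(OC(C)=O)c(C(C)(C)C=C)c2OC(C)=O)O[C@H]1c1ccc(OC(C)=O)cc1
F5 | step 12 | dihydrobenzofuran diol, (2R,3S)-2-(4-acetoxyphenyl)-3-hydroxy-3-(hydroxymethyl)-5-(2-methylbut-3-en-2-yl)-2,3-dihydrobenzofuran-4,6-diyl diacetate | OC[C@@]1(O)c2c(OC(C)=O)c(C(C)(C)C=C)c(OC(C)=O)cc2O[C@@H]1c1ccc(OC(C)=O)cc1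
F6 | step 9 | (Z)-2-iodoallyl alcohol, 4-[(Z)-3-hydroxy-2-iodoprop-1-en-1-yl]phenyl acetate | OC/C(I)=C/c1ccc(OC(C)=O)cc1
F7 | step 9 | aryl pinacol boronate, 5-[(tert-butyldimethylsilyl)oxy]-2-(2-methylbut-3-en-2-yl)-4-(4,4,5,5-tetramethyl-1,3,2-dioxaborolan-2-yl)-1,3-phenylene diacetate | C=CC(C)(C)c1c(OC(C)=O)cc(O[Si](C)(C)C(C)(C)C)c(B2OC(C)(C)C(C)(C)O2)c1OC(C)=O
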